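Start from a ratio: when G climbs at a fast rate and falls at a slow one, and the first is many times the second, the curve has a rounded top, and that top is what is examined here.

| setting | amber | red | violet | flask |
|---|---|---|---|---|
| X | 0.050 M | 0.075 M | 0.10 M | 0.10 M |
| Q | 1.3 equiv | 1.3 equiv | 2.6 equiv | 1.30 equiv |
| remark | run made earlier | run made earlier | run made earlier |  |
| time |  |  |  | 5.0 h |

| run | time / h | G / % |
|---|---|---|
| amber | 0.0833 | 13.1 |
| amber | 0.250 | 23.3 |
| amber | 0.833 | 21.2 |
| amber | 3.00 | 3.3 |
| red | 0.0833 | 15.7 |
| red | 0.250 | 28.2 |
| red | 0.833 | 20.9 |
| red | 3.00 | 3.8 |
| violet | 0.0833 | 26.1 |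
| violet | 0.250 | 29.0 |
| violet | 0.833 | 12.7 |
| violet | 3.00 | 1.9 |

(each reading ± 1 percentage point)

* the best time, 5.0 h at the latest, for G
* the amount of G, in percent of the X charged, at that time
* earliest time at which at least nineteen twentieths of that best amount are there
* latest time at which they still are



What is the slow rate? Take the logarithmic fall between the last two readings of each run, and replace the three slopes by their mean, 0.841 h⁻¹.

And the fast rate? I borrow the early rate that the forecast extrapolates to this flask, 7.50 h⁻¹, which is faster than the slow one.

How sharp is the top? For a difference of two exponentials, the fractional drop at a small offset from the peak is the product of the two rates, times the square of the offset, over 2. Setting that drop to 5.00% gives the reach of the top, the offset on either side at which 95.0% of the peak remain: 0.126 h. My window in this flask is therefore 0.252 h wide.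

But a parabola is symmetric, and this curve is not? Right: it rises faster than it falls, so I commit to the width and expect the late edge to lie further from the peak than the early edge.

The forecast, holding that “G's loss is roughly first order and barely depends on concentration”, puts the top at 0.31 h with 30.5%, and the window from 0.21 h to 0.46 h.

The flask peaks at 0.306 h with 28.5%, and its window runs from 0.194 h to 0.462 h, each inside the forecast's range.

    X + 2 Q → J (k = 0.0620 M⁻² s⁻¹)
    G ⇌ D (K = 0.110, k = 8.80 × 10⁻⁴ s⁻¹)
    G → Z (k = 4.90 × 10⁻⁴ s⁻¹)
    X + Q → G (k = 0.0100 M⁻¹ s⁻¹)

The window of this flask is 0.268 h wide against the reckoned 0.252 h, reaching 0.156 h after the top and 0.112 h before it. For amber, the forecast's 5.4 per hour stretches the reach to 0.148 h. With the forecast's peak for amber at 0.41 h, amber's reading at 0.250 h lifts to 24.7%, against a top of 26.1% for amber without the scatter. The path from G to Z is the largest single effect on the height of this flask's top: with it taken away, the highest amount of G goes from 28.5% to 63.8%.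

All runs were generated by integration from invented constants.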